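The isocoumarin is disconnected at C4a–C5 and C6–C7. Its benzene ring (C4a, C5–Cl, C6–O, C7, C8–O, C8a) shares C4a–C8a with a 2-pyranone (C1, O2, C3, C4) identical to the ring of triacetic acid lactone; the arene is therefore annulated onto that lactone at the expense of a second 2-pyranone. In one operation, inverse-demand [4+2] addition of chloroketene diethyl acetal to the methoxy ring of a pyrano[4,3-b]pyran-2,5-dione, followed by loss of CO2 and ethanol, builds the arene with chlorine and both oxygens fixed by connectivity. The precursor is the O-methylated bis-pyrone from triacetic acid lactone and malonyl dichloride; its methyl group is later condensed with a 2-deoxy-D-ribose-derived oxolane enal.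

Key step: step 4

Remark: the oxolane triad (2R,3S,5S) maps onto C4, C3 and C1 of 2-deoxy-D-ribose, with the C5 methyl cis to the C2 dienyl chain and trans to the C3 hydroxyl. TBS = tert-butyldimethylsilyl; bp = bis-pyrone numbering (methoxy ring: bp-O1, bp-C2, bp-C3, bp-C4, bp-C4a, bp-C8a). The methyl enol ether and the diethyl acetal are kept unchanged: methoxide is a poor leaving group at bp-C4, and the chloro carbon keeps the one hydrogen needed for aromatisation.

Step 1
Reactants: 1 4-hydroxy-6-methyl-2H-pyran-2-one (triacetic acid lactone); 2 malonyl dichloride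
Product: 3 4-hydroxy-7-methyl-2H,5H-pyrano[4,3-b]pyran-2,5-dione
Conditions: CF3CO2H, 70 °C
Reagents that add atoms: none
Why: Tandem C-acylation at C3 and O-acylation of the 4-hydroxyl of the hydroxypyranone by the bis-acid chloride (acylation–lactonisation) should close the second 4-hydroxy-2-pyranone ring, the standard entry to pyrano[4,3-b]pyran-2,5-diones.

Step 2
Reactants: 3 4-hydroxy-7-methyl-2H,5H-pyrano[4,3-b]pyran-2,5-dione
Product: 4 4-methoxy-7-methyl-2H,5H-pyrano[4,3-b]pyran-2,5-dione
Conditions: Me2SO4, K2CO3, acetone, reflux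
Reagents that add atoms: dimethyl sulfate, COS(=O)(=O)OC
Why: O-Alkylation of the acidic vinylogous carboxylic acid (Williamson-type methylation), which for 4-hydroxy-2-pyranones should favour the 4-methoxy-2-pyranone over the 2-methoxy-4-pyranone isomer.

Step 3
Reactants: 5 1,1-dichloro-2,2-diethoxyethane (dichloroacetaldehyde diethyl acetal)
Product: 6 2-chloro-1,1-diethoxyethene (chloroketene diethyl acetal)
Conditions: KOt-Bu, t-BuOH, 80 °C; distillation
Reagents that add atoms: none
Why: E2 dehydrochlorination of the α,α-dichloro acetal by tert-butoxide (McElvain-type ketene acetal synthesis) removes the acetal hydrogen and one chloride; the product is distilled and used fresh.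

Step 4
Reactants: 4 4-methoxy-7-methyl-2H,5H-pyrano[4,3-b]pyran-2,5-dione; 6 2-chloro-1,1-diethoxyethene
Product: 9 5-chloro-6-ethoxy-8-methoxy-3-methyl-1H-isochromen-1-one, via bridged lactone cycloadduct 7 (not isolated), via dihydroisochromenone ketal 8 (not isolated)
Conditions: 6 (4 equiv), PhMe, 110 °C, sealed tube
Reagents that add atoms: none
Why: Proposed new method: the electron-rich CHCl terminus of the ketene acetal should bond to bp-C8a of the methoxy ring, and the dienolate so formed should close from bp-C3 onto the diethoxycarbenium carbon, so that the six-membered carbocycle is closed as the second, 6-exo-trig (enolexo) bond of an asynchronous inverse-demand [4+2] to give bridged lactone 7. Retro-[4+2] loss of CO2 should give ketal 8, which can aromatise only by β-elimination of ethanol using the single hydrogen on the chloro carbon, so that C5–Cl, C6–OEt and C8–OMe follow from connectivity and not from arene substitution. The closest known reaction type is the inverse-electron-demand Diels–Alder reaction of 3- or 5-alkoxycarbonyl-2-pyranones with 1,1-dialkoxyethenes, which gives alkoxybenzoates after loss of CO2 and alcohol; here it is extended to a fused bis-pyrone and a 2-chloro ketene acetal. No stereocentre survives, since the bridgehead and CHCl centres of 7 and 8 are destroyed on aromatisation. The step needs site selectivity for the methoxy ring over the methyl-bearing ring, secured because only bp-C8a is both β to the C5 lactone carbonyl and δ to the C2 carbonyl (a coumalate-type 5-acyl-2-pyranone). It also needs regioselectivity, with the CHCl carbon going to bp-C8a and the acetal carbon to bp-C3, secured because the methoxy group makes bp-C3 the nucleophilic end of the dienolate and is too poor a leaving group for addition–elimination at bp-C4.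

Step 5
Reactants: 9 5-chloro-6-ethoxy-8-methoxy-3-methyl-1H-isochromen-1-one
Product: 10 5-chloro-6,8-dihydroxy-3-methyl-1H-isochromen-1-one
Conditions: BBr3, CH2Cl2, −78 to 20 °C; H2O
Reagents that add atoms: none
Why: Lewis-acid ether cleavage (BBr3 dealkylation) should remove the carbonyl-chelated 8-methyl ether and the 6-ethyl ether, while the enol lactone and the aryl chloride are inert, as for 6,8-dimethoxy-3-methylisocoumarins.

Step 6
Reactants: 10 5-chloro-6,8-dihydroxy-3-methyl-1H-isochromen-1-one
Product: 11 5-chloro-3-methyl-6,8-bis(TBS-oxy)-1H-isochromen-1-one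
Conditions: TBSOTf, 2,6-lutidine, CH2Cl2, 0 to 20 °C
Reagents that add atoms: tert-butyldimethylsilyl trifluoromethanesulfonate, CC(C)(C)[Si](C)(C)OS(=O)(=O)C(F)(F)F
Why: Phenol silylation with a silyl triflate and a hindered base; the triflate is chosen so that the hydrogen-bonded 8-hydroxyl is capped as well, giving base-stable, fluoride-labile protection.

Step 7
Reactants: 12 2-deoxy-D-ribose
Product: 13 2-deoxy-D-ribono-1,4-lactone [(4S,5R)-4-hydroxy-5-(hydroxymethyl)oxolan-2-one]
Conditions: Br2, H2O, 20 °C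
Reagents that add atoms: none
Why: Bromine-water oxidation of the aldose hemiacetal to the aldonic acid, which lactonises to the 1,4-lactone on concentration; C3 and C4 are not touched.

Step 8
Reactants: 13 2-deoxy-D-ribono-1,4-lactone
Product: 14 (4S,5R)-4-(TBS-oxy)-5-[(TBS-oxy)methyl]oxolan-2-one
Conditions: TBSCl, imidazole, DMF, 20 °C
Reagents that add atoms: tert-butyldimethylsilyl chloride, CC(C)(C)[Si](C)(C)Cl
Why: Standard imidazole-promoted silylation of the primary and secondary hydroxyls.

Step 9
Reactants: 14 (4S,5R)-4-(TBS-oxy)-5-[(TBS-oxy)methyl]oxolan-2-one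
Product: 15 (4S,5R)-4-(TBS-oxy)-5-[(TBS-oxy)methyl]-2-methyloxolan-2-ol (anomeric mixture)
Conditions: MeLi, THF, −78 °C; H2O
Reagents that add atoms: methyllithium, [Li]C
Why: Addition of the organolithium to the lactone carbonyl at low temperature should stop at the hemiketal (first half of a Kishi-type C-glycoside synthesis); the anomeric centre is uncontrolled and is erased in step 10.

Step 10
Reactants: 15 (4S,5R)-4-(TBS-oxy)-5-[(TBS-oxy)methyl]-2-methyloxolan-2-ol
Product: 17 (2R,3S,5S)-3-(TBS-oxy)-2-[(TBS-oxy)methyl]-5-methyloxolane, via cyclic oxocarbenium ion 16 (not isolated)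
Conditions: Et3SiH, BF3·OEt2, CH2Cl2, −78 to −40 °C
Reagents that add atoms: none
Why: Lewis-acid ionisation of the hemiketal and hydride transfer from the silane (ionic hydrogenation, Kishi-type lactol reduction) should occur on the inside face of the envelope with the C3 silyloxy group pseudoaxial, cis to that group (Woerpel model, as in β-selective 2-deoxy C-glycoside syntheses), so the methyl group ends cis to the C2 side chain and C5 is set as S.

Step 11
Reactants: 17 (2R,3S,5S)-3-(TBS-oxy)-2-[(TBS-oxy)methyl]-5-methyloxolane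
Product: 18 [(2R,3S,5S)-3-(TBS-oxy)-5-methyloxolan-2-yl]methanol
Conditions: CF3CO2H, H2O, THF, 0 °C
Reagents that add atoms: none
Why: Acid hydrolysis of silyl ethers is sterically governed, so the primary TBS ether should be cleaved selectively over the secondary one, as is routine for 3′,5′-bis-silylated 2′-deoxynucleosides.

Step 12
Reactants: 18 [(2R,3S,5S)-3-(TBS-oxy)-5-methyloxolan-2-yl]methanol
Product: 19 (2S,3S,5S)-3-(TBS-oxy)-5-methyloxolane-2-carbaldehyde
Conditions: Dess–Martin periodinane, CH2Cl2, 0 to 20 °C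
Reagents that add atoms: none
Why: Dess–Martin oxidation is near-neutral and should leave the α-alkoxy stereocentre intact (the descriptor changes from R to S only through CIP priorities); the aldehyde is used crude.

Step 13
Reactants: 19 (2S,3S,5S)-3-(TBS-oxy)-5-methyloxolane-2-carbaldehyde
Product: 20 (2E)-3-[(2R,3S,5S)-3-(TBS-oxy)-5-methyloxolan-2-yl]prop-2-enal
Conditions: Ph3P=CHCHO, PhMe, 70 °C
Reagents that add atoms: (triphenylphosphoranylidene)acetaldehyde, O=CC=P(c1ccccc1)(c1ccccc1)c1ccccc1
Why: Wittig olefination with a stabilised, non-basic ylide should give the E-enal without epimerising C2 or eliminating the β-silyloxy group.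

Step 14
Reactants: 11 5-chloro-3-methyl-6,8-bis(TBS-oxy)-1H-isochromen-1-one; 20 (2E)-3-[(2R,3S,5S)-3-(TBS-oxy)-5-methyloxolan-2-yl]prop-2-enal
Product: 22 5-chloro-3-{(3E)-2-hydroxy-4-[(2R,3S,5S)-3-(TBS-oxy)-5-methyloxolan-2-yl]but-3-en-1-yl}-6,8-bis(TBS-oxy)-1H-isochromen-1-one (both carbinol epimers), via lithium dienolate 21 (not isolated)
Conditions: LiN(SiMe3)2, THF, −78 °C; then 20; AcOH, −78 °C
Reagents that add atoms: none
Why: Lateral deprotonation of the 3-methyl group gives an anion delocalised through C3=C4 and the arene into the lactone carbonyl, as for 6,8-dialkoxy-3-methylisocoumarins and 6-methyl-2-pyranones, and this dienolate should add 1,2 to the enal (vinylogous aldol addition); the carbinol centre forms without control and is removed in step 15, and the oxolane centres are untouched.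

Step 15
Reactants: 22 aldol adduct (both carbinol epimers)
Product: 24 5-chloro-3-{(1E,3E)-4-[(2R,3S,5S)-3-(TBS-oxy)-5-methyloxolan-2-yl]buta-1,3-dien-1-yl}-6,8-bis(TBS-oxy)-1H-isochromen-1-one, via allylic mesylate 23 (not isolated)
Conditions: MsCl, Et3N, CH2Cl2, 0 °C; then DBU, 20 °C
Reagents that add atoms: none
Why: Mesylation followed by base-induced β-elimination through the acidic methylene at C3 (E1cB-type aldol dehydration) should give the fully conjugated diene, the new double bond being E as the less strained, thermodynamically preferred geometry.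

Step 16
Reactants: 24 tris-TBS diene
Product: 25 5-chloro-6,8-dihydroxy-3-{(1E,3E)-4-[(2R,3S,5S)-3-hydroxy-5-methyloxolan-2-yl]buta-1,3-dien-1-yl}-1H-isochromen-1-one
Conditions: Bu4NF, AcOH, THF, 0 to 20 °C
Reagents that add atoms: none
Why: Fluoride-mediated global desilylation should cleave the two aryl silyl ethers and the secondary alkyl silyl ether, with acetic acid buffering to protect the enol lactone and the dienyl oxolane; no stereocentre or alkene geometry is affected.

Compound list
1 | 4-hydroxy-6-methyl-2H-pyran-2-one (triacetic acid lactone) | Cc1cc(O)cc(=O)o1 | starting material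
2 | malonyl dichloride | O=C(Cl)CC(=O)Cl | starting material
3 | 4-hydroxy-7-methyl-2H,5H-pyrano[4,3-b]pyran-2,5-dione | OC1=CC(=O)OC2=C1C(=O)OC(C)=C2 | intermediate
4 | 4-methoxy-7-methyl-2H,5H-pyrano[4,3-b]pyran-2,5-dione | COC1=CC(=O)OC2=C1C(=O)OC(C)=C2 | intermediate
5 | 1,1-dichloro-2,2-diethoxyethane (dichloroacetaldehyde diethyl acetal) | CCOC(OCC)C(Cl)Cl | starting material
6 | 2-chloro-1,1-diethoxyethene (chloroketene diethyl acetal) | CCOC(OCC)=CCl | intermediate
7 | bridged lactone cycloadduct: 7-chloro-8,8-diethoxy-5-methoxy-2-oxabicyclo[2.2.2]oct-5-en-3-one whose C1 and C6 are bp-C8a and bp-C4a of the intact 6-methylpyran-2-one ring (stereoisomer mixture) | COC1=C2C(=O)OC(C)=CC23OC(=O)C1C(OCC)(OCC)C3Cl | intermediate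
8 | 5-chloro-6,6-diethoxy-8-methoxy-3-methyl-5,6-dihydro-1H-isochromen-1-one (racemic) | COC1=CC(OCC)(OCC)C(Cl)C2=C1C(=O)OC(C)=C2 | intermediate
9 | 5-chloro-6-ethoxy-8-methoxy-3-methyl-1H-isochromen-1-one | CCOc1cc(OC)c2c(=O)oc(C)cc2c1Cl | intermediate
10 | 5-chloro-6,8-dihydroxy-3-methyl-1H-isochromen-1-one | Cc1cc2c(Cl)c(O)cc(O)c2c(=O)o1 | intermediate
11 | 5-chloro-3-methyl-6,8-bis[(tert-butyldimethylsilyl)oxy]-1H-isochromen-1-one | Cc1cc2c(Cl)c(O[Si](C)(C)C(C)(C)C)cc(O[Si](C)(C)C(C)(C)C)c2c(=O)o1 | intermediate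
12 | 2-deoxy-D-ribose [(3S,4R)-3,4,5-trihydroxypentanal] | O=CC[C@H](O)[C@H](O)CO | starting material
13 | 2-deoxy-D-ribono-1,4-lactone [(4S,5R)-4-hydroxy-5-(hydroxymethyl)oxolan-2-one] | O=C1C[C@H](O)[C@@H](CO)O1 | intermediate
14 | (4S,5R)-4-(TBS-oxy)-5-[(TBS-oxy)methyl]oxolan-2-one | O=C1C[C@H](O[Si](C)(C)C(C)(C)C)[C@@H](CO[Si](C)(C)C(C)(C)C)O1 | intermediate
15 | (4S,5R)-4-(TBS-oxy)-5-[(TBS-oxy)methyl]-2-methyloxolan-2-ol (anomeric mixture) | CC1(O)C[C@H](O[Si](C)(C)C(C)(C)C)[C@@H](CO[Si](C)(C)C(C)(C)C)O1 | intermediate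
16 | (2R,3S)-3-(TBS-oxy)-2-[(TBS-oxy)methyl]-5-methyl-3,4-dihydro-2H-furan-1-ium (cyclic oxocarbenium ion) | CC1=[O+][C@H](CO[Si](C)(C)C(C)(C)C)[C@@H](O[Si](C)(C)C(C)(C)C)C1 | intermediate
17 | (2R,3S,5S)-3-(TBS-oxy)-2-[(TBS-oxy)methyl]-5-methyloxolane | C[C@H]1C[C@H](O[Si](C)(C)C(C)(C)C)[C@@H](CO[Si](C)(C)C(C)(C)C)O1 | intermediate
18 | [(2R,3S,5S)-3-(TBS-oxy)-5-methyloxolan-2-yl]methanol | C[C@H]1C[C@H](O[Si](C)(C)C(C)(C)C)[C@@H](CO)O1 | intermediate
19 | (2S,3S,5S)-3-(TBS-oxy)-5-methyloxolane-2-carbaldehyde | C[C@H]1C[C@H](O[Si](C)(C)C(C)(C)C)[C@@H](C=O)O1 | intermediate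
20 | (2E)-3-[(2R,3S,5S)-3-(TBS-oxy)-5-methyloxolan-2-yl]prop-2-enal | C[C@H]1C[C@H](O[Si](C)(C)C(C)(C)C)[C@@H](/C=C/C=O)O1 | intermediate
21 | lithium dienolate of 11 (3-methyl group deprotonated) | [Li+].[CH2-]c1cc2c(Cl)c(O[Si](C)(C)C(C)(C)C)cc(O[Si](C)(C)C(C)(C)C)c2c(=O)o1 | intermediate
22 | 5-chloro-3-{(3E)-2-hydroxy-4-[(2R,3S,5S)-3-(TBS-oxy)-5-methyloxolan-2-yl]but-3-en-1-yl}-6,8-bis(TBS-oxy)-1H-isochromen-1-one (both carbinol epimers) | C[C@H]1C[C@H](O[Si](C)(C)C(C)(C)C)[C@@H](/C=C/C(O)Cc2cc3c(Cl)c(O[Si](C)(C)C(C)(C)C)cc(O[Si](C)(C)C(C)(C)C)c3c(=O)o2)O1 | intermediate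
23 | methanesulfonate of 22 (allylic mesylate, both epimers) | C[C@H]1C[C@H](O[Si](C)(C)C(C)(C)C)[C@@H](/C=C/C(OS(C)(=O)=O)Cc2cc3c(Cl)c(O[Si](C)(C)C(C)(C)C)cc(O[Si](C)(C)C(C)(C)C)c3c(=O)o2)O1 | intermediate
24 | 5-chloro-3-{(1E,3E)-4-[(2R,3S,5S)-3-(TBS-oxy)-5-methyloxolan-2-yl]buta-1,3-dien-1-yl}-6,8-bis(TBS-oxy)-1H-isochromen-1-one | C[C@H]1C[C@H](O[Si](C)(C)C(C)(C)C)[C@@H](/C=C/C=C/c2cc3c(Cl)c(O[Si](C)(C)C(C)(C)C)cc(O[Si](C)(C)C(C)(C)C)c3c(=O)o2)O1 | intermediate
25 | 5-chloro-6,8-dihydroxy-3-{(1E,3E)-4-[(2R,3S,5S)-3-hydroxy-5-methyloxolan-2-yl]buta-1,3-dien-1-yl}-1H-isochromen-1-one | C[C@H]1C[C@H](O)[C@@H](/C=C/C=C/c2cc3c(Cl)c(O)cc(O)c3c(=O)o2)O1 | target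

Total step count: 16. Longest linear sequence: 10 steps (steps 7 to 16, from 2-deoxy-D-ribose); the arene branch takes 8 steps from triacetic acid lactone.

Steps most likely to fail

Step 4. The cycloaddition may not start because the 4-methoxy donor lowers the electrophilicity of the diene. The ketene acetal may instead add at bp-C7 of the methyl-bearing ring, displace methoxide at bp-C4, or oligomerise before it reacts. The fallback sets out from 3 and returns at 10, using only known chemistry. Treatment of 3 with KOH in aqueous methanol opens both lactones, and decarboxylation and aldol aromatisation of the resulting triketo acid should give 2,4-dihydroxy-6-methylbenzoic acid (orsellinic acid) F1. Exhaustive methylation (Me2SO4, K2CO3, acetone) gives methyl 2,4-dimethoxy-6-methylbenzoate F2. Electrophilic chlorination with SO2Cl2, para to the 2-methoxy group and next to the methyl group, gives methyl 3-chloro-4,6-dimethoxy-2-methylbenzoate F3. Lateral lithiation with LiN(i-Pr)2 at −78 °C and acylation with N-methoxy-N-methylacetamide gives methyl 3-chloro-4,6-dimethoxy-2-(2-oxopropyl)benzoate F4. BBr3 then cleaves both methyl ethers and closes the enol lactone to 10.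

Step 14. Lateral deprotonation may be incomplete, the dienolate may add in conjugate fashion to the enal, the peri silyl group may migrate or be lost under the basic conditions, or the adduct may revert by retro-aldol on warming. The fallback sets out from 11 and returns at 24, replacing aldol addition and dehydration by an olefination and bypassing 22, 23 and step 15. Wohl–Ziegler bromination of the 3-methyl group (N-bromosuccinimide, AIBN, PhCF3, 80 °C) gives 3-(bromomethyl)-5-chloro-6,8-bis(TBS-oxy)-1H-isochromen-1-one F5. Michaelis–Arbuzov reaction with triethyl phosphite gives diethyl {[5-chloro-1-oxo-6,8-bis(TBS-oxy)-1H-isochromen-3-yl]methyl}phosphonate F6. Horner–Wadsworth–Emmons olefination of 20 (LiN(SiMe3)2, THF, −78 to 0 °C) should then give the E,E-diene 24 directly.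

Step 13. The product enal may undergo a second olefination (over-homologation), and aldehyde 19 may epimerise at the α-alkoxy carbon or lose the β-silyloxy group during heating. The fallback sets out from 19 and returns at 20. Horner–Wadsworth–Emmons olefination with triethyl phosphonoacetate under Masamune–Roush conditions (LiCl, DBU, MeCN, 20 °C) gives ethyl (2E)-3-[(2R,3S,5S)-3-(TBS-oxy)-5-methyloxolan-2-yl]prop-2-enoate F7. Reduction with i-Bu2AlH (CH2Cl2, −78 °C) gives (2E)-3-[(2R,3S,5S)-3-(TBS-oxy)-5-methyloxolan-2-yl]prop-2-en-1-ol F8. Allylic oxidation with MnO2 (CH2Cl2, 20 °C) returns to 20.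

Further compounds
F1 | step 4 | 2,4-dihydroxy-6-methylbenzoic acid (orsellinic acid) | Cc1cc(O)cc(O)c1C(=O)O
F2 | step 4 | methyl 2,4-dimethoxy-6-methylbenzoate | COC(=O)c1c(C)cc(OC)cc1OC
F3 | step 4 | methyl 3-chloro-4,6-dimethoxy-2-methylbenzoate | COC(=O)c1c(C)c(Cl)c(OC)cc1OC
F4 | step 4 | methyl 3-chloro-4,6-dimethoxy-2-(2-oxopropyl)benzoate | COC(=O)c1c(CC(C)=O)c(Cl)c(OC)cc1OC
F5 | step 14 | 3-(bromomethyl)-5-chloro-6,8-bis(TBS-oxy)-1H-isochromen-1-one | BrCc1cc2c(Cl)c(O[Si](C)(C)C(C)(C)C)cc(O[Si](C)(C)C(C)(C)C)c2c(=O)o1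
F6 | step 14 | diethyl {[5-chloro-1-oxo-6,8-bis(TBS-oxy)-1H-isochromen-3-yl]methyl}phosphonate | CCOP(=O)(OCC)Cc1cc2c(Cl)c(O[Si](C)(C)C(C)(C)C)cc(O[Si](C)(C)C(C)(C)C)c2c(=O)o1
F7 | step 13 | ethyl (2E)-3-[(2R,3S,5S)-3-(TBS-oxy)-5-methyloxolan-2-yl]prop-2-enoate | C[C@H]1C[C@H](O[Si](C)(C)C(C)(C)C)[C@@H](/C=C/C(=O)OCC)O1
F8 | step 13 | (2E)-3-[(2R,3S,5S)-3-(TBS-oxy)-5-methyloxolan-2-yl]prop-2-en-1-ol | C[C@H]1C[C@H](O[Si](C)(C)C(C)(C)C)[C@@H](/C=C/CO)O1
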